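**Retrosynthetic overview**

- The target comes from its 3'-O-methyl ether by a final thiolate demethylation.
- Ring B (C1, C5–C9) is the only ring that is made. It is cut at C1–C8: a tertiary C8 cation is captured by the enol carbon C1 of a dearomatised acylphloroglucinol, as in the biosynthesis, and this sets C1 and C8.
- C5–C6 is cut by alkylative dearomatisation of the diprenylated acylphloroglucinol with an enantiopure C20 triflate that already carries C7.
- The C20 unit comes from geranic acid and geranyl bromide by an auxiliary-controlled deconjugative alkylation.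
- Ring A is bought as phloroglucinol and is acylated and prenylated before ring B is closed.

Assumption: C1–C9 in the explanations are the atoms of the bicyclo[3.3.1]nonane core of the target (C1 and C5 bridgeheads, C9 the bridging carbonyl), and enolised triketones are drawn as one of their rapidly interconverting tautomers.

**Step 1**
Reactants: 1 phloroglucinol (benzene-1,3,5-triol); 2 3-methoxybenzoyl chloride
Product: 3 (3-methoxyphenyl)(2,4,6-trihydroxyphenyl)methanone
Conditions: AlCl3 (4 equiv), PhNO2, 60 °C; aq. HCl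
Reagents that add atoms: none
Why: Friedel–Crafts acylation of the threefold-symmetric, strongly activated arene gives a single regioisomer and stops after one acylation because the aryl ketone deactivates the ring, while the non-chelated meta methyl ether is not cleaved by AlCl3 at this temperature.

**Step 2**
Reactants: 3 (3-methoxyphenyl)(2,4,6-trihydroxyphenyl)methanone; 4 prenyl bromide (1-bromo-3-methylbut-2-ene)
Product: 6 (3-methoxyphenyl)[2,4,6-trihydroxy-3,5-bis(3-methylbut-2-en-1-yl)phenyl]methanone, via monoprenyl ketone 5 (not isolated)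
Conditions: 4 (2.2 equiv), 10% aq. KOH, 0 °C; aq. HCl
Reagents that add atoms: none
Why: Base-mediated double C-prenylation (SN2 alkylation of the ambident phenoxide through carbon), in which water solvates the oxygens and steers the soft allylic bromide to the two free ring carbons in turn, while the methyl ether keeps the second aryl ring out of the reaction.

**Step 3**
Reactants: 7 geranic acid, (2E)-3,7-dimethylocta-2,6-dienoic acid; 8 (4S)-4-benzyl-1,3-oxazolidin-2-one
Product: 10 (4S)-4-benzyl-3-[(2E)-3,7-dimethylocta-2,6-dienoyl]-1,3-oxazolidin-2-one, via mixed pivalic anhydride 9 (not isolated)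
Conditions: PivCl, Et3N, THF, −20 °C; then 8, LiCl, rt
Reagents that add atoms: none
Why: N-Acylation of the Evans oxazolidinone through the mixed pivalic anhydride (LiCl/Et3N variant), mild enough to leave the (2E) enoate geometry untouched.

**Step 4**
Reactants: 10 (4S)-4-benzyl-3-[(2E)-3,7-dimethylocta-2,6-dienoyl]-1,3-oxazolidin-2-one; 11 geranyl bromide, (2E)-1-bromo-3,7-dimethylocta-2,6-diene
Product: 12 (4S)-4-benzyl-3-[(2S,4E)-5,9-dimethyl-2-(6-methylhepta-1,5-dien-2-yl)deca-4,8-dienoyl]-1,3-oxazolidin-2-one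
Conditions: NaN(SiMe3)2, THF, −78 °C; then 11, −78 → −40 °C
Reagents that add atoms: none
Why: Evans deconjugative α-alkylation, in which the base removes a γ-proton from the methyl group syn to the carbonyl and the chelated sodium dienolate is alkylated at the α-carbon by SN2 attack on the allylic bromide from the face opposite the benzyl group; this sets the (2S) centre (the future C7, R in the target) with the usual high diastereoselectivity and moves the acid-derived alkene to the 1,1-disubstituted position.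

**Step 5**
Reactants: 12 (4S)-4-benzyl-3-[(2S,4E)-5,9-dimethyl-2-(6-methylhepta-1,5-dien-2-yl)deca-4,8-dienoyl]-1,3-oxazolidin-2-one
Product: 13 (2S,4E)-5,9-dimethyl-2-(6-methylhepta-1,5-dien-2-yl)deca-4,8-dien-1-ol
Conditions: LiBH4, MeOH (1 equiv), Et2O, 0 °C
Reagents that add atoms: none
Why: Reductive cleavage of the N-acyl oxazolidinone with LiBH4 gives the primary alcohol without touching the four alkenes and without epimerisation, because the α-centre is never enolised.

**Step 6**
Reactants: 13 (2S,4E)-5,9-dimethyl-2-(6-methylhepta-1,5-dien-2-yl)deca-4,8-dien-1-ol; 6 (3-methoxyphenyl)[2,4,6-trihydroxy-3,5-bis(3-methylbut-2-en-1-yl)phenyl]methanone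
Product: 15 (6R)-6-[(2R,4E)-5,9-dimethyl-2-(6-methylhepta-1,5-dien-2-yl)deca-4,8-dien-1-yl]-3,5-dihydroxy-2-(3-methoxybenzoyl)-4,6-bis(3-methylbut-2-en-1-yl)cyclohexa-2,4-dien-1-one, via triflate 14 (not isolated)
Conditions: 13, Tf2O, 2,6-lutidine, CH2Cl2, −78 °C; pentane, cold filtration; filtrate into 6, LiN(SiMe3)2 (3.1 equiv), THF, −78 → 0 °C; aq. HCl
Reagents that add atoms: none
Why: Alkylative dearomatisation, in which the trilithium salt of 6 is C-alkylated (SN2) by the primary triflate at a prenyl-bearing ring carbon rather than at the acyl-bearing one and so creates the quaternary centre that becomes C5; the remote C7 centre gives no useful facial bias, so 15 (6R) forms with its 6S epimer (about 1:1) and is separated from it by preparative HPLC before the acid step, since the 6S epimer would lead to the 7-endo diastereomer.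

**Step 7**
Reactants: 15 (6R)-6-[(2R,4E)-5,9-dimethyl-2-(6-methylhepta-1,5-dien-2-yl)deca-4,8-dien-1-yl]-3,5-dihydroxy-2-(3-methoxybenzoyl)-4,6-bis(3-methylbut-2-en-1-yl)cyclohexa-2,4-dien-1-one
Product: 17 (1S,5S,7R,8S)-7-[(2E)-3,7-dimethylocta-2,6-dien-1-yl]-4-hydroxy-3-(3-methoxybenzoyl)-8-methyl-1,5-bis(3-methylbut-2-en-1-yl)-8-(4-methylpent-3-en-1-yl)bicyclo[3.3.1]non-3-ene-2,9-dione, via tertiary carbocation 16 (not isolated)
Conditions: HCO2H (98%), 0 → 23 °C, 2 h
Reagents that add atoms: none
Why: Proposed new method: Markovnikov protonation of the 1,1-disubstituted alkene gives the tertiary cation 16 at the carbon that becomes C8, and the prenyl-bearing enol carbon C1, the same nucleophile as in the biosynthesis, captures it through a chair transition state with the C7 geranyl group equatorial, so that the existing centres (future C5 and C7) dictate C1 (S), while C8 (S) follows because the larger 4-methylpent-3-enyl arm takes the site eclipsing the C7–H bond (later equatorial) and the methyl group the site flanked by C6 and the geranyl group (later axial); O-capture gives a tertiary vinylogous ester that re-ionises in HCO2H, cations formed at the remote double bonds revert to alkene, and the acyl-bearing C3 is too electron-poor to compete, so the C1–C8 bonded bicycle is the sink; the closest known reaction type is the formic acid mediated biomimetic cationic cyclisation of dearomatised prenylated acylphloroglucinols to bicyclo[3.3.1]nonane cores with a gem-dimethyl C8, together with Lewis acid α-tert-alkylation of enol derivatives, and what is new is the unprotected enol, the stereogenic C8 and the number of competing alkenes.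

**Step 8**
Reactants: 17 (1S,5S,7R,8S)-7-[(2E)-3,7-dimethylocta-2,6-dien-1-yl]-4-hydroxy-3-(3-methoxybenzoyl)-8-methyl-1,5-bis(3-methylbut-2-en-1-yl)-8-(4-methylpent-3-en-1-yl)bicyclo[3.3.1]non-3-ene-2,9-dione
Product: 18 (1S,5S,7R,8S)-7-[(2E)-3,7-dimethylocta-2,6-dien-1-yl]-4-hydroxy-3-(3-hydroxybenzoyl)-8-methyl-1,5-bis(3-methylbut-2-en-1-yl)-8-(4-methylpent-3-en-1-yl)bicyclo[3.3.1]non-3-ene-2,9-dione
Conditions: NaSEt (10 equiv), DMF, 100 °C; aq. HCl
Reagents that add atoms: none
Why: Aryl methyl ether cleavage by SN2 attack of ethanethiolate on the O-methyl group, with the β-triketone sitting as its unreactive enolate; none of the four stereocentres can epimerise because C1, C5 and C8 are quaternary and C7 is not α to a carbonyl.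

**Compound list**

1 | phloroglucinol (benzene-1,3,5-triol) | Oc1cc(O)cc(O)c1 | starting material
2 | 3-methoxybenzoyl chloride | COc1cccc(c1)C(Cl)=O | starting material
3 | (3-methoxyphenyl)(2,4,6-trihydroxyphenyl)methanone | COc1cccc(c1)C(=O)c1c(O)cc(O)cc1O | intermediate
4 | prenyl bromide (1-bromo-3-methylbut-2-ene) | CC(C)=CCBr | starting material
5 | (3-methoxyphenyl)[2,4,6-trihydroxy-3-(3-methylbut-2-en-1-yl)phenyl]methanone (monoprenyl ketone, not isolated) | COc1cccc(c1)C(=O)c1c(O)cc(O)c(CC=C(C)C)c1O | intermediate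
6 | (3-methoxyphenyl)[2,4,6-trihydroxy-3,5-bis(3-methylbut-2-en-1-yl)phenyl]methanone | COc1cccc(c1)C(=O)c1c(O)c(CC=C(C)C)c(O)c(CC=C(C)C)c1O | intermediate
7 | geranic acid, (2E)-3,7-dimethylocta-2,6-dienoic acid | CC(C)=CCC/C(C)=C/C(=O)O | starting material
8 | (4S)-4-benzyl-1,3-oxazolidin-2-one | O=C1N[C@@H](Cc2ccccc2)CO1 | starting material
9 | (2E)-3,7-dimethylocta-2,6-dienoic 2,2-dimethylpropanoic anhydride (mixed pivalic anhydride, not isolated) | CC(C)=CCC/C(C)=C/C(=O)OC(=O)C(C)(C)C | intermediate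
10 | (4S)-4-benzyl-3-[(2E)-3,7-dimethylocta-2,6-dienoyl]-1,3-oxazolidin-2-one | CC(C)=CCC/C(C)=C/C(=O)N1[C@@H](Cc2ccccc2)COC1=O | intermediate
11 | geranyl bromide, (2E)-1-bromo-3,7-dimethylocta-2,6-diene | CC(C)=CCC/C(C)=C/CBr | starting material
12 | (4S)-4-benzyl-3-[(2S,4E)-5,9-dimethyl-2-(6-methylhepta-1,5-dien-2-yl)deca-4,8-dienoyl]-1,3-oxazolidin-2-one | CC(C)=CCC/C(C)=C/C[C@@H](C(=C)CCC=C(C)C)C(=O)N1[C@@H](Cc2ccccc2)COC1=O | intermediate
13 | (2S,4E)-5,9-dimethyl-2-(6-methylhepta-1,5-dien-2-yl)deca-4,8-dien-1-ol | CC(C)=CCC/C(C)=C/C[C@@H](C(=C)CCC=C(C)C)CO | intermediate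
14 | (2S,4E)-5,9-dimethyl-2-(6-methylhepta-1,5-dien-2-yl)deca-4,8-dien-1-yl trifluoromethanesulfonate (triflate, not isolated) | CC(C)=CCC/C(C)=C/C[C@@H](C(=C)CCC=C(C)C)COS(=O)(=O)C(F)(F)F | intermediate
15 | (6R)-6-[(2R,4E)-5,9-dimethyl-2-(6-methylhepta-1,5-dien-2-yl)deca-4,8-dien-1-yl]-3,5-dihydroxy-2-(3-methoxybenzoyl)-4,6-bis(3-methylbut-2-en-1-yl)cyclohexa-2,4-dien-1-one | CC(C)=CCC/C(C)=C/C[C@@H](C(=C)CCC=C(C)C)C[C@]1(CC=C(C)C)C(O)=C(CC=C(C)C)C(O)=C(C(=O)c2cccc(OC)c2)C1=O | intermediate
16 | tertiary carbocation formed from 15 by protonation of the terminal CH2 of its 1,1-disubstituted alkene (cationic carbon is the future C8; 6S and 2R; not isolated) | CC(C)=CCC/C(C)=C/C[C@@H]([C+](C)CCC=C(C)C)C[C@]1(CC=C(C)C)C(O)=C(CC=C(C)C)C(O)=C(C(=O)c2cccc(OC)c2)C1=O | intermediate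
17 | (1S,5S,7R,8S)-7-[(2E)-3,7-dimethylocta-2,6-dien-1-yl]-4-hydroxy-3-(3-methoxybenzoyl)-8-methyl-1,5-bis(3-methylbut-2-en-1-yl)-8-(4-methylpent-3-en-1-yl)bicyclo[3.3.1]non-3-ene-2,9-dione | CC(C)=CCC/C(C)=C/C[C@@H]1C[C@]2(CC=C(C)C)C(=O)[C@@](CC=C(C)C)(C(=O)C(C(=O)c3cccc(OC)c3)=C2O)[C@@]1(C)CCC=C(C)C | intermediate
18 | (1S,5S,7R,8S)-7-[(2E)-3,7-dimethylocta-2,6-dien-1-yl]-4-hydroxy-3-(3-hydroxybenzoyl)-8-methyl-1,5-bis(3-methylbut-2-en-1-yl)-8-(4-methylpent-3-en-1-yl)bicyclo[3.3.1]non-3-ene-2,9-dione (CNP0285073.1) | CC(C)=CCC/C(C)=C/C[C@@H]1C[C@]2(CC=C(C)C)C(=O)[C@@](CC=C(C)C)(C(=O)C(C(=O)c3cccc(O)c3)=C2O)[C@@]1(C)CCC=C(C)C | target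

**Step count and risks**

Total step count: 8. Longest linear sequence: 6 steps (7 → 10 → 12 → 13 → 15 → 17 → 18); the aromatic branch (1 → 3 → 6) joins at step 6.

The three steps most likely to fail:

Step 7 (cationic ring closure). The prenyl group on the quaternary ring carbon is protonated about as easily as the 1,1-disubstituted alkene, and its cation can close the same ring to an 8,8-dimethyl isomer. Further risks are oxygen instead of carbon capture, loss of the C7 configuration if 16 sheds a proton toward the tetrasubstituted alkene, and a poor ratio at C8. The fallback sets out from 15 and comes back at 17. It makes the cation by ionising a C–O bond instead of protonating an alkene among five prenyl-type double bonds. Mukaiyama hydration of 15 (Mn(dpm)3 cat., PhSiH3, O2, i-PrOH, 0 °C) is a hydrogen-atom-transfer reaction that picks the 1,1-disubstituted alkene over the trisubstituted ones. It gives the tertiary alcohol (6R)-3,5-dihydroxy-6-[(2R,4E)-2-(2-hydroxy-6-methylhept-5-en-2-yl)-5,9-dimethyldeca-4,8-dien-1-yl]-2-(3-methoxybenzoyl)-4,6-bis(3-methylbut-2-en-1-yl)cyclohexa-2,4-dien-1-one F1. In HCO2H/CH2Cl2 at −10 °C its tertiary C–O bond should ionise much faster than a trisubstituted alkene is protonated, and the resulting cation 16 closes to 17 as in step 7.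

Step 6 (alkylative dearomatisation). The hard triflate may alkylate oxygen, SN2 at a β-branched carbon onto a fully substituted nucleophilic carbon is slow, and there is no control at the new ring carbon, so about half of the material is the 6S epimer. The fallback sets out from 13 and comes back at 17. It replaces the mono-electrophile by a 1,3-bis-electrophile that brings both ring B bonds in one flask. Mukaiyama hydration of 13 (same reagents) gives the diol (2R,4E)-2-(2-hydroxy-6-methylhept-5-en-2-yl)-5,9-dimethyldeca-4,8-dien-1-ol F2. SO2Cl2 and imidazole in CH2Cl2 at −40 °C close it to the cyclic sulfate (5R)-5-[(2E)-3,7-dimethylocta-2,6-dien-1-yl]-4-methyl-4-(4-methylpent-3-en-1-yl)-1,3,2-dioxathiane 2,2-dioxide F3. The trilithium salt of 6 opens F3 at its primary carbon, a softer and more carbon-selective alkylation than with a triflate, to give the lithium tertiary-alkyl sulfate monoester of the C-alkylated dienone F4. Acidifying the same flask with HCO2H ionises the tertiary sulfate to cation 16, which closes to 17. Compounds 14 and 15 and the alkene protonation are by-passed, and the ring-carbon epimers are separated at the stage of 17.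

Step 8 (late demethylation). Hot thiolate on a polyene β-triketone may give incomplete cleavage, thiol addition to the alkenes or retro-Claisen loss of the aroyl group. The fallback sets out from 6 and comes back at 18. It exchanges the methyl ether for a silyl ether while the molecule is still a robust arene. NaSEt in DMF at 100 °C on 6 gives the tetraphenol (3-hydroxyphenyl)[2,4,6-trihydroxy-3,5-bis(3-methylbut-2-en-1-yl)phenyl]methanone F5. TBSCl and imidazole silylate its only unhindered, non-chelated phenol to give the silyl ether (3-{[tert-butyl(dimethyl)silyl]oxy}phenyl)[2,4,6-trihydroxy-3,5-bis(3-methylbut-2-en-1-yl)phenyl]methanone F6. Alkylation with 14 and ring closure in HCO2H, run as in steps 6 and 7, give the 3'-O-silyl analogue of 15 F7 and the 3'-O-silyl analogue of 17 F8. Bu4NF in THF at 0 °C then frees 18.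

**Further compounds**

F1 | step 7 | (6R)-3,5-dihydroxy-6-[(2R,4E)-2-(2-hydroxy-6-methylhept-5-en-2-yl)-5,9-dimethyldeca-4,8-dien-1-yl]-2-(3-methoxybenzoyl)-4,6-bis(3-methylbut-2-en-1-yl)cyclohexa-2,4-dien-1-one (both epimers at the carbinol carbon) | CC(C)=CCC/C(C)=C/C[C@@H](C(C)(O)CCC=C(C)C)C[C@]1(CC=C(C)C)C(O)=C(CC=C(C)C)C(O)=C(C(=O)c2cccc(OC)c2)C1=O
F2 | step 6 | (2R,4E)-2-(2-hydroxy-6-methylhept-5-en-2-yl)-5,9-dimethyldeca-4,8-dien-1-ol (both epimers at the carbinol carbon) | CC(C)=CCC/C(C)=C/C[C@@H](C(C)(O)CCC=C(C)C)CO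
F3 | step 6 | (5R)-5-[(2E)-3,7-dimethylocta-2,6-dien-1-yl]-4-methyl-4-(4-methylpent-3-en-1-yl)-1,3,2-dioxathiane 2,2-dioxide (both epimers at C4) | CC(C)=CCC/C(C)=C/C[C@@H]1COS(=O)(=O)OC1(C)CCC=C(C)C
F4 | step 6 | lithium 2-{(2R,4E)-1-[(1R)-2,4-dihydroxy-5-(3-methoxybenzoyl)-1,3-bis(3-methylbut-2-en-1-yl)-6-oxocyclohexa-2,4-dien-1-yl]-5,9-dimethyldeca-4,8-dien-2-yl}-6-methylhept-5-en-2-yl sulfate | [Li+].CC(C)=CCC/C(C)=C/C[C@@H](C(C)(OS(=O)(=O)[O-])CCC=C(C)C)C[C@]1(CC=C(C)C)C(O)=C(CC=C(C)C)C(O)=C(C(=O)c2cccc(OC)c2)C1=O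
F5 | step 8 | (3-hydroxyphenyl)[2,4,6-trihydroxy-3,5-bis(3-methylbut-2-en-1-yl)phenyl]methanone | Oc1cccc(c1)C(=O)c1c(O)c(CC=C(C)C)c(O)c(CC=C(C)C)c1O
F6 | step 8 | (3-{[tert-butyl(dimethyl)silyl]oxy}phenyl)[2,4,6-trihydroxy-3,5-bis(3-methylbut-2-en-1-yl)phenyl]methanone | CC(C)(C)[Si](C)(C)Oc1cccc(c1)C(=O)c1c(O)c(CC=C(C)C)c(O)c(CC=C(C)C)c1O
F7 | step 8 | (6R)-2-(3-{[tert-butyl(dimethyl)silyl]oxy}benzoyl)-6-[(2R,4E)-5,9-dimethyl-2-(6-methylhepta-1,5-dien-2-yl)deca-4,8-dien-1-yl]-3,5-dihydroxy-4,6-bis(3-methylbut-2-en-1-yl)cyclohexa-2,4-dien-1-one | CC(C)=CCC/C(C)=C/C[C@@H](C(=C)CCC=C(C)C)C[C@]1(CC=C(C)C)C(O)=C(CC=C(C)C)C(O)=C(C(=O)c2cccc(O[Si](C)(C)C(C)(C)C)c2)C1=O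
F8 | step 8 | (1S,5S,7R,8S)-3-(3-{[tert-butyl(dimethyl)silyl]oxy}benzoyl)-7-[(2E)-3,7-dimethylocta-2,6-dien-1-yl]-4-hydroxy-8-methyl-1,5-bis(3-methylbut-2-en-1-yl)-8-(4-methylpent-3-en-1-yl)bicyclo[3.3.1]non-3-ene-2,9-dione | CC(C)=CCC/C(C)=C/C[C@@H]1C[C@]2(CC=C(C)C)C(=O)[C@@](CC=C(C)C)(C(=O)C(C(=O)c3cccc(O[Si](C)(C)C(C)(C)C)c3)=C2O)[C@@]1(C)CCC=C(C)C
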